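**Retrosynthetic overview** (locants follow the isochromene numbering of the target: C1, O2, C3, C4, C4a, C5–C8, C8a)
1. The pyran is formed last: the O2–C3 bond is made by 6-endo-dig addition of the C1 hydroxymethyl group to a C4a pentenynyl arm, so the carbocycle is built first and the pyran second.
2. Key disconnection: C5–C6 and C7–C8 of the cyclohexenone, formed together in a stepwise formal [4+2] between a chiral vinylketeniminium ion (C8, C8a, C4a, C5) and a Z enediol derivative (C6, C7) that already carries the aryl ester on O7 and a silyl group on O6.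
3. Enabling feature: in the carbocycle C4a–C5–C6–C7–C8–C8a the C8 ketone is conjugated with the ring-fusion alkene C4a=C8a and C5 is the γ-methylene of that enone. C8 (electrophile) and C5 (nucleophile) are therefore the ends of a vinylketene synthon, the cis O6/O7 pair on C6–C7 maps onto an enol silyl ether/enol ester, and both new bonds are polarity-matched.
4. Four-carbon unit: methyl but-2-ynoate → Z iodoacrylate → Sonogashira coupling (pentenynyl arm) → deconjugative α-alkylation (brings in C1 with O2) → amide of trans-2,5-dimethylpyrrolidine, the temporary controller of C7.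
5. Two-carbon unit: orsellinic acid + methyl 2-bromopropanoate → silylation, methylation, reduction to the aldehyde, enol silylation; end game: global desilylation, then gold-catalysed ring closure.

Key step: step 12

Remark: the enantiomer of the auxiliary is chosen to deliver the (6R,7R) series in step 12; the sense of induction is not assigned in advance.

**Step 1**
Reactants: 1 (E)-1-bromoprop-1-ene; 2 ethynyltrimethylsilane
Product: 3 (E)-trimethyl(pent-3-en-1-yn-1-yl)silane
Conditions: PdCl2(PPh3)2 (2 mol %), CuI (4 mol %), i-Pr2NH, THF, 23 °C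
Reagents that add atoms: none
Why: Sonogashira coupling of the alkenyl bromide with the silyl-capped alkyne should proceed with retention of the E geometry and gives the enyne in a non-volatile, storable form.

**Step 2**
Reactants: 4 methyl but-2-ynoate
Product: 5 methyl (Z)-3-iodobut-2-enoate
Conditions: NaI, AcOH, 115 °C
Reagents that add atoms: sodium iodide, [Na+].[I-]
Why: Conjugate addition of iodide to the ynoate followed by anti protonation (hydroiodination) should give the Z β-iodoacrylate, a standard stereodefined partner for cross-coupling.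

**Step 3**
Reactants: 5 methyl (Z)-3-iodobut-2-enoate; 3 (E)-trimethyl(pent-3-en-1-yn-1-yl)silane
Product: 6 methyl (2Z,6E)-3-methylocta-2,6-dien-4-ynoate
Conditions: PdCl2(PPh3)2 (3 mol %), CuI (6 mol %), CsF, Et3N, DMF, 23 °C
Reagents that add atoms: none
Why: Sonogashira coupling with fluoride-triggered desilylation in the flask should transfer the pentenynyl group to the alkenyl iodide with retention of both double-bond geometries and without handling the volatile free enyne.

**Step 4**
Reactants: 6 methyl (2Z,6E)-3-methylocta-2,6-dien-4-ynoate; 7 (chloromethoxy)tri(propan-2-yl)silane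
Product: 8 methyl (6E)-3-methylidene-2-({[tri(propan-2-yl)silyl]oxy}methyl)oct-6-en-4-ynoate (racemic)
Conditions: LiN(i-Pr)2, THF/DMPU, −78 °C; then 7, −78 → −40 °C; cold aq. NH4Cl
Reagents that add atoms: none
Why: γ-Deprotonation gives the extended ester enolate, which should be alkylated at its α-carbon (deconjugative α-alkylation), so that the future C1 with O2 is attached to the future C8a and the alkene moves to the C4a=C5 methylidene position needed later; the new stereocentre forms as a racemate and is destroyed in step 12.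

**Step 5**
Reactants: 8 methyl (6E)-3-methylidene-2-({[tri(propan-2-yl)silyl]oxy}methyl)oct-6-en-4-ynoate
Product: 9 (6E)-3-methylidene-2-({[tri(propan-2-yl)silyl]oxy}methyl)oct-6-en-4-ynoic acid (racemic)
Conditions: Me3SnOH, ClCH2CH2Cl, 70 °C; 5% aq. HCl wash
Reagents that add atoms: trimethyltin hydroxide, C[Sn](C)(C)O (one carboxyl oxygen)
Why: Me3SnOH-mediated ester hydrolysis works under near-neutral conditions, which should avoid base-induced reconjugation of the alkene and β-elimination of the silyloxy group.

**Step 6**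
Reactants: 9 (6E)-3-methylidene-2-({[tri(propan-2-yl)silyl]oxy}methyl)oct-6-en-4-ynoic acid; 10 trans-2,5-dimethylpyrrolidine of the handedness that delivers (1R,6R)-22 in step 12
Product: 12 (6E)-1-(trans-2,5-dimethylpyrrolidin-1-yl)-3-methylidene-2-({[tri(propan-2-yl)silyl]oxy}methyl)oct-6-en-4-yn-1-one (both epimers at C2), via acid chloride 11 (not isolated)
Conditions: 1-chloro-N,N,2-trimethylprop-1-en-1-amine, CH2Cl2, 0 °C; then 10, Et3N, −20 → 23 °C
Reagents that add atoms: 1-chloro-N,N,2-trimethylprop-1-en-1-amine, CC(C)=C(Cl)N(C)C (chlorine of 11 only)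
Why: Neutral conversion of the acid into its chloride with the α-chloroenamine followed by N-acylation of the hindered secondary amine (Schotten–Baumann-type amide formation) installs the C2-symmetric controller, and any ketene formed from 11 by Et3N would be captured by the amine to give the same amide.

**Step 7**
Reactants: 13 2,4-dihydroxy-6-methylbenzoic acid (orsellinic acid); 14 methyl 2-bromopropanoate (racemic)
Product: 15 1-methoxy-1-oxopropan-2-yl 2,4-dihydroxy-6-methylbenzoate (racemic)
Conditions: KHCO3, DMF, 23 °C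
Reagents that add atoms: none
Why: SN2 O-alkylation of the carboxylate by the α-bromo ester builds the hindered di-ortho-substituted ester without any attack on its carbonyl group, and hydrogencarbonate is too weak a base to ionise the phenols.

**Step 8**
Reactants: 15 1-methoxy-1-oxopropan-2-yl 2,4-dihydroxy-6-methylbenzoate
Product: 16 1-methoxy-1-oxopropan-2-yl 2-hydroxy-6-methyl-4-{[tri(propan-2-yl)silyl]oxy}benzoate
Conditions: i-Pr3SiCl, imidazole, CH2Cl2, 0 → 23 °C
Reagents that add atoms: chlorotri(propan-2-yl)silane, CC(C)[Si](Cl)(C(C)C)C(C)C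
Why: Silyl ether formation should occur selectively at the free 4-hydroxyl because the 2-hydroxyl is held in a hydrogen bond to the ester carbonyl and is flanked by it.

**Step 9**
Reactants: 16 1-methoxy-1-oxopropan-2-yl 2-hydroxy-6-methyl-4-{[tri(propan-2-yl)silyl]oxy}benzoate
Product: 17 1-methoxy-1-oxopropan-2-yl 2-methoxy-6-methyl-4-{[tri(propan-2-yl)silyl]oxy}benzoate
Conditions: MeOH, PPh3, diisopropyl azodicarboxylate, THF, 0 → 23 °C
Reagents that add atoms: methanol, CO
Why: Mitsunobu etherification should methylate the hydrogen-bonded phenol under neutral conditions that leave the aryl silyl ether and both esters untouched.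

**Step 10**
Reactants: 17 1-methoxy-1-oxopropan-2-yl 2-methoxy-6-methyl-4-{[tri(propan-2-yl)silyl]oxy}benzoate
Product: 18 1-oxopropan-2-yl 2-methoxy-6-methyl-4-{[tri(propan-2-yl)silyl]oxy}benzoate (racemic)
Conditions: i-Bu2AlH (1.1 equiv), CH2Cl2, −78 °C; MeOH, then aq. KNaC4H4O6
Reagents that add atoms: none
Why: Partial reduction of the α-acyloxy methyl ester by i-Bu2AlH should stop at the aldehyde through the chelated tetrahedral aluminium alkoxide, while the di-ortho-substituted, electron-rich aryl ester is too hindered to react at −78 °C.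

**Step 11**
Reactants: 18 1-oxopropan-2-yl 2-methoxy-6-methyl-4-{[tri(propan-2-yl)silyl]oxy}benzoate
Product: 19 (Z)-1-{[tert-butyl(dimethyl)silyl]oxy}prop-1-en-2-yl 2-methoxy-6-methyl-4-{[tri(propan-2-yl)silyl]oxy}benzoate
Conditions: t-BuMe2SiOTf, Et3N, CH2Cl2, 0 → 23 °C
Reagents that add atoms: tert-butyldimethylsilyl trifluoromethanesulfonate, CC(C)(C)[Si](C)(C)OS(=O)(=O)C(F)(F)F
Why: Soft enolisation with silyl triflate and amine (enol silyl ether formation) removes the stereocentre and should favour the Z isomer with the two oxygens cis (cis effect of 1,2-dioxygenated alkenes, silyloxy group away from the methyl group).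

**Step 12**
Reactants: 12 (6E)-1-(trans-2,5-dimethylpyrrolidin-1-yl)-3-methylidene-2-({[tri(propan-2-yl)silyl]oxy}methyl)oct-6-en-4-yn-1-one; 19 (Z)-1-{[tert-butyl(dimethyl)silyl]oxy}prop-1-en-2-yl 2-methoxy-6-methyl-4-{[tri(propan-2-yl)silyl]oxy}benzoate
Product: 22 (1R,6R)-6-{[tert-butyl(dimethyl)silyl]oxy}-1-methyl-2-oxo-4-[(E)-pent-3-en-1-yn-1-yl]-3-({[tri(propan-2-yl)silyl]oxy}methyl)cyclohex-3-en-1-yl 2-methoxy-6-methyl-4-{[tri(propan-2-yl)silyl]oxy}benzoate, via vinylketeniminium triflate 20 (not isolated), via cyclohexenyliminium triflate 21 (not isolated)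
Conditions: (CF3SO2)2O, 2,6-di-tert-butyl-4-methylpyridine, CH2Cl2, −40 → 0 °C; then 19, −78 → 23 °C; then aq. NaHCO3, THF, 23 °C
Reagents that add atoms: water, O (oxygen of the C8 ketone); trifluoromethanesulfonic anhydride, O=S(=O)(OS(=O)(=O)C(F)(F)F)C(F)(F)F (counter-ion of 20 and 21 only)
Why: Proposed new method: triflic anhydride and the hindered pyridine turn amide 12 into vinylketeniminium ion 20, whose sp carbon C8 is attacked by C7 of 19 (the carbon β to the silyloxy group, the stronger of the two oxygen donors), and the resulting 2-aminodiene/silyloxocarbenium pair closes from its terminal carbon C5 onto C6 to give the conjugated iminium ion 21, hydrolysed to enone 22, so that C7–C8 and C5–C6 form in one flask in a polarity-matched, stepwise formal [4+2]. The closest known reaction types are the [2+2] cycloaddition of keteniminium salts with alkenes, which is known to show high facial selectivity with trans-2,5-dimethylpyrrolidine amides, the annulations that use a vinylketene as a four-carbon unit, and the Lewis-acid opening of 3-alkoxycyclobutanones to 1,4-zwitterions. The only ring closed is the cyclohexenone, by a 6-(enolendo)-exo-trig attack of the dienamine γ-carbon on the oxocarbenium ion, and a cyclobutaniminium ion from the competing four-membered closure at C8a is a donor–acceptor cyclobutane that should reopen and drain into the unstrained, conjugated six-membered iminium ion. C7 is set in the first bond formation by the C2-symmetric auxiliary, whose two methyl groups lie above and below the plane in which the nucleophile approaches C8 and so differentiate the enantiofaces of the enol ether (auxiliary control), and C6 is set relative to C7 in the ring closure through a chair-like transition state with C7–CH3 and C6–OSi pseudo-equatorial, which keeps the two oxygens cis as they are in the Z enol ether. The step needs regioselectivity for C7 (secured by silyloxy over acyloxy donation), attack on the side of the vinyl arm so that the diene can close (secured by the bulkier silyloxymethyl arm on the other side) and inertness of the ester carbonyl towards the cations (secured by its two ortho substituents).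

**Step 13**
Reactants: 22 (1R,6R)-6-{[tert-butyl(dimethyl)silyl]oxy}-1-methyl-2-oxo-4-[(E)-pent-3-en-1-yn-1-yl]-3-({[tri(propan-2-yl)silyl]oxy}methyl)cyclohex-3-en-1-yl 2-methoxy-6-methyl-4-{[tri(propan-2-yl)silyl]oxy}benzoate
Product: 23 (1R,6R)-6-hydroxy-3-(hydroxymethyl)-1-methyl-2-oxo-4-[(E)-pent-3-en-1-yn-1-yl]cyclohex-3-en-1-yl 4-hydroxy-2-methoxy-6-methylbenzoate
Conditions: HF·pyridine, pyridine, THF, 0 → 23 °C
Reagents that add atoms: none
Why: Fluoride-driven cleavage of the three silyl ethers by pyridine-buffered HF is slightly acidic, so neither acyl shift from O7 to O6 nor retro-aldol opening of the β-hydroxy ketone is expected, and the acid-sensitive dienyl enol ether is not yet present.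

**Step 14**
Reactants: 23 (1R,6R)-6-hydroxy-3-(hydroxymethyl)-1-methyl-2-oxo-4-[(E)-pent-3-en-1-yn-1-yl]cyclohex-3-en-1-yl 4-hydroxy-2-methoxy-6-methylbenzoate
Product: 24 (6R,7R)-6-hydroxy-7-methyl-8-oxo-3-[(E)-prop-1-en-1-yl]-5,6,7,8-tetrahydro-1H-isochromen-7-yl 4-hydroxy-2-methoxy-6-methylbenzoate
Conditions: Ph3PAuNTf2 (3 mol %), CH2Cl2, 23 °C
Reagents that add atoms: none
Why: Gold-catalysed 6-endo-dig hydroalkoxylation (cycloisomerisation) should let the C1 hydroxyl add to alkyne carbon C3, which is the δ-carbon of the ynenone and carries the propenyl donor, so closure at C3 is favoured over 5-exo closure at C4, with the proton ending on C4 and no stereocentre formed.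

**Compound list**
1 | (E)-1-bromoprop-1-ene | C/C=C/Br | starting material
2 | ethynyltrimethylsilane | C#C[Si](C)(C)C | starting material
3 | (E)-trimethyl(pent-3-en-1-yn-1-yl)silane | C/C=C/C#C[Si](C)(C)C | intermediate
4 | methyl but-2-ynoate | CC#CC(=O)OC | starting material
5 | methyl (Z)-3-iodobut-2-enoate | C/C(I)=C/C(=O)OC | intermediate
6 | methyl (2Z,6E)-3-methylocta-2,6-dien-4-ynoate | C/C=C/C#C/C(C)=C\C(=O)OC | intermediate
7 | (chloromethoxy)tri(propan-2-yl)silane | CC(C)[Si](OCCl)(C(C)C)C(C)C | starting material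
8 | methyl (6E)-3-methylidene-2-({[tri(propan-2-yl)silyl]oxy}methyl)oct-6-en-4-ynoate (racemic) | C/C=C/C#CC(=C)C(CO[Si](C(C)C)(C(C)C)C(C)C)C(=O)OC | intermediate
9 | (6E)-3-methylidene-2-({[tri(propan-2-yl)silyl]oxy}methyl)oct-6-en-4-ynoic acid (racemic) | C/C=C/C#CC(=C)C(CO[Si](C(C)C)(C(C)C)C(C)C)C(=O)O | intermediate
10 | trans-2,5-dimethylpyrrolidine (one enantiomer; configuration of the auxiliary not encoded in the SMILES of 10, 12, 20 and 21) | CC1CCC(C)N1 | starting material
11 | (6E)-3-methylidene-2-({[tri(propan-2-yl)silyl]oxy}methyl)oct-6-en-4-ynoyl chloride (racemic, not isolated) | C/C=C/C#CC(=C)C(CO[Si](C(C)C)(C(C)C)C(C)C)C(=O)Cl | intermediate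
12 | (6E)-1-(trans-2,5-dimethylpyrrolidin-1-yl)-3-methylidene-2-({[tri(propan-2-yl)silyl]oxy}methyl)oct-6-en-4-yn-1-one (both epimers at C2) | C/C=C/C#CC(=C)C(CO[Si](C(C)C)(C(C)C)C(C)C)C(=O)N1C(C)CCC1C | intermediate
13 | 2,4-dihydroxy-6-methylbenzoic acid (orsellinic acid) | Cc1cc(O)cc(O)c1C(=O)O | starting material
14 | methyl 2-bromopropanoate (racemic) | COC(=O)C(C)Br | starting material
15 | 1-methoxy-1-oxopropan-2-yl 2,4-dihydroxy-6-methylbenzoate (racemic) | COC(=O)C(C)OC(=O)c1c(C)cc(O)cc1O | intermediate
16 | 1-methoxy-1-oxopropan-2-yl 2-hydroxy-6-methyl-4-{[tri(propan-2-yl)silyl]oxy}benzoate (racemic) | COC(=O)C(C)OC(=O)c1c(C)cc(O[Si](C(C)C)(C(C)C)C(C)C)cc1O | intermediate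
17 | 1-methoxy-1-oxopropan-2-yl 2-methoxy-6-methyl-4-{[tri(propan-2-yl)silyl]oxy}benzoate (racemic) | COC(=O)C(C)OC(=O)c1c(C)cc(O[Si](C(C)C)(C(C)C)C(C)C)cc1OC | intermediate
18 | 1-oxopropan-2-yl 2-methoxy-6-methyl-4-{[tri(propan-2-yl)silyl]oxy}benzoate (racemic) | CC(C=O)OC(=O)c1c(C)cc(O[Si](C(C)C)(C(C)C)C(C)C)cc1OC | intermediate
19 | (Z)-1-{[tert-butyl(dimethyl)silyl]oxy}prop-1-en-2-yl 2-methoxy-6-methyl-4-{[tri(propan-2-yl)silyl]oxy}benzoate | C/C(OC(=O)c1c(C)cc(O[Si](C(C)C)(C(C)C)C(C)C)cc1OC)=C/O[Si](C)(C)C(C)(C)C | intermediate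
20 | trans-2,5-dimethyl-1-[(6E)-3-methylidene-2-({[tri(propan-2-yl)silyl]oxy}methyl)octa-1,6-dien-4-yn-1-ylidene]pyrrolidin-1-ium trifluoromethanesulfonate (vinylketeniminium triflate, not isolated) | C/C=C/C#CC(=C)C(CO[Si](C(C)C)(C(C)C)C(C)C)=C=[N+]1C(C)CCC1C.[O-]S(=O)(=O)C(F)(F)F | intermediate
21 | 1-[(5R,6S)-5-{[tert-butyl(dimethyl)silyl]oxy}-6-[(2-methoxy-6-methyl-4-{[tri(propan-2-yl)silyl]oxy}benzoyl)oxy]-6-methyl-3-[(E)-pent-3-en-1-yn-1-yl]-2-({[tri(propan-2-yl)silyl]oxy}methyl)cyclohex-2-en-1-ylidene]-trans-2,5-dimethylpyrrolidin-1-ium trifluoromethanesulfonate (cyclohexenyliminium triflate, not isolated; same spatial arrangement as 22) | C/C=C/C#CC1=C(CO[Si](C(C)C)(C(C)C)C(C)C)C(=[N+]2C(C)CCC2C)[C@](C)(OC(=O)c2c(C)cc(O[Si](C(C)C)(C(C)C)C(C)C)cc2OC)[C@H](O[Si](C)(C)C(C)(C)C)C1.[O-]S(=O)(=O)C(F)(F)F | intermediate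
22 | (1R,6R)-6-{[tert-butyl(dimethyl)silyl]oxy}-1-methyl-2-oxo-4-[(E)-pent-3-en-1-yn-1-yl]-3-({[tri(propan-2-yl)silyl]oxy}methyl)cyclohex-3-en-1-yl 2-methoxy-6-methyl-4-{[tri(propan-2-yl)silyl]oxy}benzoate | C/C=C/C#CC1=C(CO[Si](C(C)C)(C(C)C)C(C)C)C(=O)[C@](C)(OC(=O)c2c(C)cc(O[Si](C(C)C)(C(C)C)C(C)C)cc2OC)[C@H](O[Si](C)(C)C(C)(C)C)C1 | intermediate
23 | (1R,6R)-6-hydroxy-3-(hydroxymethyl)-1-methyl-2-oxo-4-[(E)-pent-3-en-1-yn-1-yl]cyclohex-3-en-1-yl 4-hydroxy-2-methoxy-6-methylbenzoate | C/C=C/C#CC1=C(CO)C(=O)[C@](C)(OC(=O)c2c(C)cc(O)cc2OC)[C@H](O)C1 | intermediate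
24 | (6R,7R)-6-hydroxy-7-methyl-8-oxo-3-[(E)-prop-1-en-1-yl]-5,6,7,8-tetrahydro-1H-isochromen-7-yl 4-hydroxy-2-methoxy-6-methylbenzoate | C/C=C/C1=CC2=C(CO1)C(=O)[C@](C)(OC(=O)c1c(C)cc(O)cc1OC)[C@H](O)C2 | target

**Step count and risks**
Total step count: 14. Longest linear sequence: 8 steps (steps 2, 3, 4, 5, 6, 12, 13, 14; the arene branch, steps 7–14, is equally long).

Steps most likely to fail:

1. Step 12 (proposed new method). What may go wrong: addition of the enol ether with low facial selectivity under the auxiliary, arrest at the four-membered ring, or interception of the cation before the second bond forms. Fallback with reactions of established type: setting out from acid 9, converted into chloride 11 as in step 6, and from enol ether 19, a ZnCl2-mediated Mukaiyama-type C-acylation in CH2Cl2 should give the keto aldehyde F1. Me2AlCl at −78 °C should then bring about the intramolecular carbonyl-ene (vinylogous aldol) cyclisation to the racemic cis hydroxy enone F2. Silylation with t-BuMe2SiOTf/2,6-lutidine gives racemic 22, whose enantiomers are separated by HPLC on cellulose tris(3,5-dimethylphenylcarbamate), and the (1R,6R) enantiomer rejoins the route at 22.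

2. Step 14. What may go wrong: ring closure at the wrong alkyne carbon (5-exo instead of 6-endo) or degradation of the dienyl enol ether by the Lewis-acidic catalyst. Fallback: setting out from 23, morpholine in MeOH should add to the δ-carbon (C3) of the ynenone to give the enaminone F3. Pyridinium p-toluenesulfonate in toluene then lets the C1 hydroxyl displace morpholine at C3 by addition–elimination, which can only close the six-membered ring, and the route is rejoined at 24.

3. Step 13. What may go wrong: slow cleavage of the hindered secondary silyl ether next to the quaternary carbon, so that forcing fluoride conditions cause shift of the aroyl group from O7 to O6 or retro-aldol ring opening. Fallback by a change of protecting group: setting out from 18, Et3SiOTf/Et3N should give the triethylsilyl enol ether F4, which is taken with 12 through the conditions of step 12 to the triethylsilyl analogue F5. The labile secondary silyl ether of F5 is cleaved together with the two triisopropylsilyl ethers by buffered HF·pyridine at 0 °C, and the route is rejoined at 23.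

**Further compounds**
F1 | step 12 | (8E)-2-methyl-5-methylidene-1,3-dioxo-4-({[tri(propan-2-yl)silyl]oxy}methyl)dec-8-en-6-yn-2-yl 2-methoxy-6-methyl-4-{[tri(propan-2-yl)silyl]oxy}benzoate (racemic, both diastereomers) | C/C=C/C#CC(=C)C(CO[Si](C(C)C)(C(C)C)C(C)C)C(=O)C(C)(C=O)OC(=O)c1c(C)cc(O[Si](C(C)C)(C(C)C)C(C)C)cc1OC
F2 | step 12 | racemic cis-6-hydroxy-1-methyl-2-oxo-4-[(E)-pent-3-en-1-yn-1-yl]-3-({[tri(propan-2-yl)silyl]oxy}methyl)cyclohex-3-en-1-yl 2-methoxy-6-methyl-4-{[tri(propan-2-yl)silyl]oxy}benzoate (racemate; the 1R,6R enantiomer is drawn) | C/C=C/C#CC1=C(CO[Si](C(C)C)(C(C)C)C(C)C)C(=O)[C@](C)(OC(=O)c2c(C)cc(O[Si](C(C)C)(C(C)C)C(C)C)cc2OC)[C@H](O)C1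
F3 | step 14 | (1R,6R)-6-hydroxy-3-(hydroxymethyl)-1-methyl-4-[(3E)-2-(morpholin-4-yl)penta-1,3-dien-1-yl]-2-oxocyclohex-3-en-1-yl 4-hydroxy-2-methoxy-6-methylbenzoate (enamine double bond geometry not fixed) | C/C=C/C(=CC1=C(CO)C(=O)[C@](C)(OC(=O)c2c(C)cc(O)cc2OC)[C@H](O)C1)N1CCOCC1
F4 | step 13 | (Z)-1-[(triethylsilyl)oxy]prop-1-en-2-yl 2-methoxy-6-methyl-4-{[tri(propan-2-yl)silyl]oxy}benzoate | C/C(OC(=O)c1c(C)cc(O[Si](C(C)C)(C(C)C)C(C)C)cc1OC)=C/O[Si](CC)(CC)CC
F5 | step 13 | (1R,6R)-1-methyl-2-oxo-4-[(E)-pent-3-en-1-yn-1-yl]-6-[(triethylsilyl)oxy]-3-({[tri(propan-2-yl)silyl]oxy}methyl)cyclohex-3-en-1-yl 2-methoxy-6-methyl-4-{[tri(propan-2-yl)silyl]oxy}benzoate | C/C=C/C#CC1=C(CO[Si](C(C)C)(C(C)C)C(C)C)C(=O)[C@](C)(OC(=O)c2c(C)cc(O[Si](C(C)C)(C(C)C)C(C)C)cc2OC)[C@H](O[Si](CC)(CC)CC)C1
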